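**Assumptions and locants.** (2S)-Pinocembrin and tert-butyl 5-oxopentanoate are treated as catalogue compounds. Flavanone numbering is used for the aromatic part. Side-chain carbons run C1′ (lactone C=O) to C11′ (PhCH=). C5′, C7′ and C9′ are pyran C6, C4 and C2.

**Target as read from the SMILES.** The descriptors are 2S, 5′R, 7′R, 9′R. The 10-membered aryl lactone is O7–C1′…C7′–C8–C7. On the pyran, the styryl group and the C4′ chain are cis (equatorial). The C8-aryl and the 9′-OH sit on the opposite face (axial).

## Retrosynthetic overview
1. Target 16 comes from mild hydrolysis of the C9′ methyl ketal and 5-O-TBS ether of macrocycle 15. The hemiketal configuration is thermodynamic.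
2. Key step: the 10-membered ring is closed at the C8(aryl)–C7′ bond, not at the ester. Ester 14 undergoes an intramolecular vinylogous (carbon-Ferrier) Friedel–Crafts reaction that sets C7′ and C9′ from C5′.
3. Ester 14 comes from ordinary intermolecular esterification of 5-O-TBS-(S)-pinocembrin 13 (C2 bought, C6 shielded) with pseudo-glycal acid 10.
4. Acid 10 comes from 1,2-addition of (E)-styryllithium to (R)-dihydropyranone 7, which comes from allylboration, acryloylation and RCM of aldehyde 1 (sets C5′).
5. Ring order: flavanone (bought), then dihydropyran (RCM), then the 10-membered lactone together with the saturated pyran (one step), then the hemiketal.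

## Route

**Step 1**
Reactants: 1 tert-butyl 5-oxopentanoate; 2 allylmagnesium bromide
Product: 3 tert-butyl (5R)-5-hydroxyoct-7-enoate
Conditions: (−)-Ipc2BOMe [(+)-α-pinene series], 2, Et2O, 0 °C; then 1, −78 °C; NaBO3·4H2O workup
Reagents that add atoms: allylmagnesium bromide, C=CC[Mg]Br
Why: Brown asymmetric allylboration through a closed chair transition state gives the (R)-carbinol (C5′), and the hindered tert-butyl ester neither reacts nor δ-lactonises.

**Step 2**
Reactants: 3; 4 acryloyl chloride
Product: 5 tert-butyl (5R)-5-(acryloyloxy)oct-7-enoate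
Conditions: 4, i-Pr2NEt, DMAP (cat.), CH2Cl2, 0 °C
Reagents that add atoms: acryloyl chloride, C=CC(=O)Cl
Why: DMAP-catalysed O-acylation, with C5′ untouched.

**Step 3**
Reactants: 5
Product: 6 tert-butyl 4-[(2R)-6-oxo-3,6-dihydro-2H-pyran-2-yl]butanoate
Conditions: Grubbs II (3 mol %), CH2Cl2 (0.01 M), reflux
Reagents that add atoms: none
Why: Ring-closing metathesis of an acrylate with a terminal alkene loses ethylene and gives the six-membered lactone with a necessarily cis C7′=C8′ bond.

**Step 4**
Reactants: 6
Product: 7 4-[(2R)-6-oxo-3,6-dihydro-2H-pyran-2-yl]butanoic acid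
Conditions: TFA/CH2Cl2 1:3, 0 °C to rt
Reagents that add atoms: none
Why: Acidolysis of the tert-butyl ester (loss of isobutene) is done here because nothing acid-labile is present yet, and the enoate lactone is inert to TFA.

**Step 5**
Reactants: 7; 8 (E)-β-bromostyrene
Product: 9 4-[(2R,6R)-6-hydroxy-6-[(E)-styryl]-3,6-dihydro-2H-pyran-2-yl]butanoic acid (lactol, major anomer drawn)
Conditions: 8, t-BuLi (2 equiv per Br), Et2O, −78 °C; add 2.15 equiv of the styryllithium to 7, THF, −78 °C; AcOH quench at −78 °C; use at once
Reagents that add atoms: (E)-styryllithium from 8, [Li]/C=C/c1ccccc1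
Why: The first equivalent forms the inert lithium carboxylate and the second adds 1,2 to the lactone C=O (organolithium–lactone addition); the lithium lactolate survives until quench so there is no over-addition, Li–Br exchange retains E geometry, and the cis ring alkene holds the product as the cyclic lactol.

**Step 6**
Reactants: 9
Product: 10 4-[(2R,6R)-6-methoxy-6-[(E)-styryl]-3,6-dihydro-2H-pyran-2-yl]butanoic acid (kept as its Et3NH+ salt)
Conditions: MeOH, PPTS (10 mol %), 3 Å MS, 0 °C; quench with Et3N; concentrate
Reagents that add atoms: methanol, CO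
Why: Ferrier-type O-ketalisation through the pyranylium ion places OMe pseudo-axial at C9′ (anomeric effect) and locks C5′–O so it cannot δ-lactonise onto C1′; this anomeric centre is erased in step 10.

**Step 7**
Reactants: 11 (2S)-pinocembrin
Product: 12 (2S)-5,7-bis(tert-butyldimethylsilyloxy)flavanone
Conditions: TBSOTf (2.4 equiv), 2,6-lutidine, CH2Cl2, −20 to 0 °C
Reagents that add atoms: TBSOTf, CC(C)(C)[Si](C)(C)OS(=O)(=O)C(F)(F)F
Why: Silyl triflate silylates even the chelated 5-OH, and the weak hindered base does not trigger the retro-oxa-Michael ring opening that would racemise C2.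

**Step 8**
Reactants: 12
Product: 13 (2S)-5-(tert-butyldimethylsilyloxy)-7-hydroxyflavanone
Conditions: TBAF (1.0 equiv)/AcOH (1.2 equiv), THF, −40 °C
Reagents that add atoms: none
Why: This is a selective aryl silyl ether cleavage, because the unhindered 7-phenoxide (para to the carbonyl) is the best leaving group, the same order as selective 7-O-deacylation of flavonoids; the buffer protects C2.

**Step 9**
Reactants: 10; 13
Product: 14 (2S)-5-TBSO-4-oxoflavan-7-yl 4-[(2R,6R)-6-methoxy-6-[(E)-styryl]-3,6-dihydro-2H-pyran-2-yl]butanoate
Conditions: MNBA (1.2 equiv), Et3N, DMAP (0.2 equiv), CH2Cl2, 0 °C to rt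
Reagents that add atoms: none
Why: Shiina mixed-anhydride esterification runs under basic conditions, so the ketal survives, and 7-OH is the only free hydroxyl.

**Step 10 (key step)**
Reactants: 14
Product: 15 macrocyclic methyl ketal (2S,5′R,7′R,9′R), which is the target bearing 9′-OMe and 5-OTBS
Conditions: slow addition of 14 to TMSOTf (0.3 equiv), 4 Å MS, CH2Cl2 (final 1 mM), −78 to −30 °C; Et3N quench
Reagents that add atoms: none (isomerisation; the OMe leaves and returns to C9′)
Why: Proposed new method: Lewis acid reversibly ionises the doubly allylic ketal to a 2-styryl-5,6-dihydropyranylium ion for which O-return is degenerate, and the tethered arene attacks the γ-terminus C7′ (C9′ is fully substituted) through C8, which is para to 5-OSi and ortho to O1 while C6 is walled off between OTBS and the acyloxy group; pseudo-axial attack on the half-chair anti to the pseudo-equatorial C5′ chain gives the 5′,7′-trans (7′R) ring, and the proton released on rearomatisation protonates the 2-alkoxydiene at C8′ so that MeOH re-adds axially (9′R); the closest known reaction types are carbon-Ferrier aryl C-glycosylation, C4-arylation of flavylium ions by phloroglucinol-type rings, oxocarbenium (Prins) macrocyclisation, and aryl cinnamate to dihydrocoumarin cyclisation, which shows O-acyl arenes alkylating ortho.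

**Step 11**
Reactants: 15
Product: 16 target (CID 21592353)
Conditions: HF·pyridine, THF/H2O 10:1, 0 °C to rt; pH 6 buffer workup; avoid base
Reagents that add atoms: water, O
Why: One mildly acidic reagent cleaves the carbonyl-flanked aryl TBS ether and hydrolyses the styryl-activated ketal, and the hemiketal equilibrates to the anomer with axial OH and equatorial styryl (anomeric effect, and it avoids a styryl/aryl 1,3-diaxial clash), which is 9′R; base is excluded because it would open the hemiketal and let C5′–OH translactonise.

## Compound list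
| No. | Name | SMILES | Role |
|---|---|---|---|
| 1 | tert-butyl 5-oxopentanoate | O=CCCCC(=O)OC(C)(C)C | starting material |
| 2 | allylmagnesium bromide | C=CC[Mg]Br | starting material |
| 3 | tert-butyl (5R)-5-hydroxyoct-7-enoate | C=CC[C@H](O)CCCC(=O)OC(C)(C)C | intermediate |
| 4 | acryloyl chloride | C=CC(=O)Cl | starting material |
| 5 | tert-butyl (5R)-5-(acryloyloxy)oct-7-enoate | C=CC[C@H](OC(=O)C=C)CCCC(=O)OC(C)(C)C | intermediate |
| 6 | tert-butyl 4-[(2R)-6-oxo-3,6-dihydro-2H-pyran-2-yl]butanoate | O=C1C=CC[C@@H](CCCC(=O)OC(C)(C)C)O1 | intermediate |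
| 7 | 4-[(2R)-6-oxo-3,6-dihydro-2H-pyran-2-yl]butanoic acid | O=C1C=CC[C@@H](CCCC(=O)O)O1 | intermediate |
| 8 | (E)-β-bromostyrene | Br/C=C/c1ccccc1 | starting material |
| 9 | (2R,6R)-lactol acid | OC(=O)CCC[C@@H]1CC=C[C@](O)(/C=C/c2ccccc2)O1 | intermediate |
| 10 | (2R,6R)-methyl ketal acid | OC(=O)CCC[C@@H]1CC=C[C@](OC)(/C=C/c2ccccc2)O1 | intermediate |
| 11 | (2S)-pinocembrin | O=C1C[C@@H](c2ccccc2)Oc2cc(O)cc(O)c12 | starting material |
| 12 | (2S)-5,7-bis-O-TBS-pinocembrin | O=C1C[C@@H](c2ccccc2)Oc2cc(O[Si](C)(C)C(C)(C)C)cc(O[Si](C)(C)C(C)(C)C)c12 | intermediate |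
| 13 | (2S)-5-O-TBS-pinocembrin | O=C1C[C@@H](c2ccccc2)Oc2cc(O)cc(O[Si](C)(C)C(C)(C)C)c12 | intermediate |
| 14 | 7-O-ester of 13 with 10 | O=C(Oc1cc(O[Si](C)(C)C(C)(C)C)c2C(=O)C[C@@H](c3ccccc3)Oc2c1)CCC[C@@H]1CC=C[C@](OC)(/C=C/c2ccccc2)O1 | intermediate |
| 15 | macrocyclic 9′-OMe, 5-OTBS compound | O=C1CCC[C@@H]2C[C@H](C[C@](OC)(/C=C/c3ccccc3)O2)c2c(cc(O[Si](C)(C)C(C)(C)C)c3c2O[C@H](c2ccccc2)CC3=O)O1 | intermediate |
| 16 | target (2S,5′R,7′R,9′R) | O=C1CCC[C@@H]2C[C@H](C[C@](O)(/C=C/c3ccccc3)O2)c2c(cc(O)c3c2O[C@H](c2ccccc2)CC3=O)O1 | target |

## Summary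
Total steps: 11. Longest linear sequence: 9 (steps 1–6 and 9–11).

**Steps most likely to fail**
1. **Step 10.** The arene may be too weak a nucleophile, oligomers may form, the cis diastereomer may compete, or the cation may lose a proton to give a trienone.
   - Fallback: form the C8–C7′ bond intermolecularly. React the allyl ester of 10 with the more nucleophilic bis-silyl ether 12 (unconstrained axial attack, C6 flanked by two OTBS groups).
   - Then carry out Pd(0) deallylation and 7-O-desilylation, and close the ring at the ester by Shiina macrolactonisation with C5′–O still locked in the ketal.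
2. **Steps 5 and 6.** γ-Deprotonation or 1,4-addition may occur on the enoate lactone, or the opened lactol may drift from Z to E.
   - Fallback: reach the same pyranylium precursor from the C7′-oxo pattern. Cyclise an (R)-β-hydroxy ynone (C7′=O, C8′≡C9′–styryl) by Au(I)/Ag(I) 6-endo closure to the 2-styryl-2,3-dihydro-4H-pyran-4-one.
   - Then apply Luche reduction, Ferrier methanolysis and LiOH saponification of a methyl ester to obtain 10.
3. **Step 8.** The 7-O versus 5-O desilylation may be unselective, which would also undermine C8 regiocontrol.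
   - Fallback: skip the free phenol. Convert 10 to its acyl fluoride and couple it directly with 12 under catalytic fluoride (silyl ether/acyl fluoride exchange at the more labile 7-OSi).
   - Alternatively, replace 13 with commercial (S)-alpinetin (5-OMe shields C6) and finish with chelation-assisted BCl3 demethylation followed by an aqueous quench.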